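**Plan**
- Retrosynthesis: the exocyclic C=C is cut first (aldol condensation of a ring CH2 with a (Z)-enal). Next the ring bond between that CH2 and the O-bearing quaternary carbon is cut, which unfolds the bromo-hydroxy-cyclopentenone to a 2,5-disubstituted 3-bromofuran. The furan then loses its two α-substituents to give 3-bromofuran.
- Enabling feature: the ring is a 4-hydroxycyclopent-2-en-1-one. Its C1(=O), C2(Br)=C3H and C4(OH)(octenyl) are C2, C3, C4 and C5 of a furan at the same oxidation level, and its C5 is a furfuryl carbon. Hydration at furan C5 followed by 4π electrocyclisation (oxa-Piancatelli) therefore makes the C4–C5 bond, the ketone, the α-bromoenone and the tertiary alcohol in one operation.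
- Forward: 3-bromofuran is lithiated twice (CH2OMe next to Br, then the (Z)-octenyl chain at the far α-carbon). The carbocycle arises in step 4. The ester chain is joined last by aldol addition/elimination with a (Z)-enal made by Z-retentive cross-metathesis and oxidation.
- Stereochemistry: the single stereocentre is set in step 4 by a chiral Brønsted acid that biases the sense of conrotation. The two Z alkenes come from (Z)-oct-2-en-1-ol and (Z)-but-2-ene-1,4-diol. The E exocyclic alkene comes from the E1cB elimination.

Key step: step 4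

Remark 1: which antipode of the chiral acid gives the (4S)-hydroxyenone cannot be predicted with confidence; the (R)-acid is written, and the (S)-acid is to be used if it proves to give the other enantiomer.
Remark 2: the carbinol carbon is S in 9, 10, 15, 16 and 17 and R in 18 and 19 only because the neighbouring ring carbon gains priority when it becomes sp2; the spatial arrangement is the same throughout.

Step 1
Reactants: 1 (2Z)-oct-2-en-1-ol
Product: 2 (2Z)-1-bromooct-2-ene
Conditions: CBr4, PPh3, CH2Cl2, 0 °C
Reagents that add atoms: carbon tetrabromide, BrC(Br)(Br)Br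
Why: Appel reaction: the alkoxyphosphonium ion is displaced by bromide in an SN2 step at the primary carbon under neutral conditions, so the Z alkene should survive; the bromide is used without storage.

Step 2
Reactants: 3 3-bromofuran
Product: 5 3-bromo-2-(methoxymethyl)furan, via (3-bromofuran-2-yl)lithium 4 (not isolated)
Conditions: LiN(i-Pr)2, THF, −78 °C; then MOMCl, −78 °C to rt
Reagents that add atoms: chloromethyl methyl ether, COCCl
Why: Directed deprotonation followed by SN2 alkylation: the C2 proton, flanked by the ring oxygen and the bromine, is the most acidic and is removed by the amide base at −78 °C without bromine–lithium exchange, and the furyllithium is trapped by the α-chloro ether.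

Step 3
Reactants: 5 3-bromo-2-(methoxymethyl)furan; 2 (2Z)-1-bromooct-2-ene
Product: 7 3-bromo-2-(methoxymethyl)-5-[(2Z)-oct-2-en-1-yl]furan, via [4-bromo-5-(methoxymethyl)furan-2-yl]lithium 6 (not isolated)
Conditions: LiN(i-Pr)2, THF, −78 °C; then 2, −78 to 0 °C
Reagents that add atoms: none
Why: Heteroaryl lithiation/allylation: the only α-proton left (C5) is removed in preference to the β-proton, and the furyllithium displaces bromide from the primary allylic bromide at its α-carbon (SN2), which leaves the Z alkene in place.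

Step 4
Reactants: 7 3-bromo-2-(methoxymethyl)-5-[(2Z)-oct-2-en-1-yl]furan
Product: 9 (4S)-2-bromo-4-hydroxy-4-[(2Z)-oct-2-en-1-yl]cyclopent-2-en-1-one, via ring-opened dienol 8 (not isolated)
Conditions: (R)-3,3′-bis(2,4,6-triisopropylphenyl)-1,1′-binaphthyl-2,2′-diyl N-(trifluoromethylsulfonyl)phosphoramide (10 mol %), H2O (5 equiv), CHCl3, 50 °C
Reagents that add atoms: water, O
Why: Proposed new method: the strong chiral acid ionises the furfuryl methyl ether (loss of methanol) to a 5-alkyl-stabilised furfuryl cation, water adds at the octenyl-bearing ring carbon, the hemiketal opens to the dienol 8, and its O-protonated form, a 2-bromo-1,4-dihydroxypentadienyl cation, closes by thermal 4π conrotatory electrocyclisation between the exocyclic CH2 and the oxocarbenium carbon before proton loss unveils the α-bromoenone. The closest known reaction types are the racemic oxa-Piancatelli rearrangement of 2-furylcarbinols (including 5-alkylfurans, which give 4-alkyl-4-hydroxycyclopentenones) and the chiral-phosphoric-acid-catalysed aza-Piancatelli and Nazarov cyclisations; an enantioselective version with water that forms a fully substituted carbinol carbon goes beyond them. The five-membered ring is closed in the 4π-conrotatory mode of a pentadienyl cation, formally a 5-(enolendo)-exo-trig aldol of the dienol onto the protonated ketone. The one new stereocentre, the carbinol carbon C4, should be set by the phosphoramide anion, which can hydrogen-bond to both OH groups of the cation and so favour one helical sense of conrotation. The step needs water to enter at the ring carbon (attack at the exocyclic carbon only returns a furfuryl alcohol that re-ionises, so the material is funnelled forward) and the new C–C bond to start from the CH2 terminus and not from the doubly activated allylic CH2 of the side chain, which is secured because ring opening delivers the dienol regiospecifically and it should cyclise before it can tautomerise to the free enedione.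

Step 5
Reactants: 9 (4S)-2-bromo-4-hydroxy-4-[(2Z)-oct-2-en-1-yl]cyclopent-2-en-1-one
Product: 10 (4S)-2-bromo-4-[(2Z)-oct-2-en-1-yl]-4-[(trimethylsilyl)oxy]cyclopent-2-en-1-one
Conditions: N-(trimethylsilyl)imidazole, CH2Cl2, rt
Reagents that add atoms: N-(trimethylsilyl)imidazole, C[Si](C)(C)n1ccnc1
Why: Silylation of the tertiary alcohol with a neutral silyl-transfer reagent that does not enolise the ketone; the ether blocks retro-aldol opening and alkoxide chemistry in steps 8 and 9.

Step 6
Reactants: 11 methyl hex-5-enoate; 12 (2Z)-but-2-ene-1,4-diol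
Product: 13 methyl (5Z)-7-hydroxyhept-5-enoate
Conditions: Ru(SIMes)(S2C6H2Cl2)(=CH-C6H4-2-O-i-Pr) (5 mol %; SIMes = 1,3-dimesitylimidazolidin-2-ylidene, S2C6H2Cl2 = 3,6-dichlorobenzene-1,2-dithiolate), 12 (2 equiv), THF, 22 °C
Reagents that add atoms: none
Why: Stereoretentive (Z-selective) olefin cross-metathesis: with the dithiolate catalyst the substituents of the metallacyclobutane point away from the N-heterocyclic carbene, so the Z geometry of the diol partner is passed on to the new allylic alcohol.

Step 7
Reactants: 13 methyl (5Z)-7-hydroxyhept-5-enoate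
Product: 14 methyl (5Z)-7-oxohept-5-enoate
Conditions: Dess–Martin periodinane, pyridine, CH2Cl2, 0 °C
Reagents that add atoms: none
Why: Dess–Martin oxidation of the allylic alcohol under buffered, near-neutral conditions, chosen so that the Z-enal is not isomerised; the aldehyde is used at once.

Step 8
Reactants: 10 (4S)-2-bromo-4-[(2Z)-oct-2-en-1-yl]-4-[(trimethylsilyl)oxy]cyclopent-2-en-1-one; 14 methyl (5Z)-7-oxohept-5-enoate
Product: 16 methyl (5Z)-7-[(2S)-4-bromo-5-oxo-2-[(2Z)-oct-2-en-1-yl]-2-[(trimethylsilyl)oxy]cyclopent-3-en-1-yl]-7-hydroxyhept-5-enoate (mixture of diastereomers at the two new centres), via lithium cyclopentadienolate 15 (not isolated)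
Conditions: LiN(i-Pr)2, THF, −78 °C; then 14, −78 °C; aq. NH4Cl
Reagents that add atoms: none
Why: Aldol addition: the ketone has only one enolisable position (the ring CH2), its kinetic lithium enolate should add 1,2 to the enal at −78 °C faster than it attacks the ester, and the two new stereocentres need no control because step 9 removes them.

Step 9
Reactants: 16 methyl (5Z)-7-[(2S)-4-bromo-5-oxo-2-[(2Z)-oct-2-en-1-yl]-2-[(trimethylsilyl)oxy]cyclopent-3-en-1-yl]-7-hydroxyhept-5-enoate
Product: 18 methyl (5Z,7E)-7-[(2R)-4-bromo-5-oxo-2-[(2Z)-oct-2-en-1-yl]-2-[(trimethylsilyl)oxy]cyclopent-3-en-1-ylidene]hept-5-enoate, via allylic mesylate 17 (not isolated)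
Conditions: MsCl, Et3N, CH2Cl2, −20 °C; then DBU, 0 °C
Reagents that add atoms: none
Why: Mesylation of the secondary allylic alcohol followed by E1cB elimination through the ring dienolate should give the cross-conjugated dienone with the E geometry (chain carbon anti to the carbonyl) favoured, as in other 2-alkylidene cycloalkanones; any Z isomer is removed by chromatography.

Step 10
Reactants: 18 methyl (5Z,7E)-7-[(2R)-4-bromo-5-oxo-2-[(2Z)-oct-2-en-1-yl]-2-[(trimethylsilyl)oxy]cyclopent-3-en-1-ylidene]hept-5-enoate
Product: 19 bromovulone I, methyl (5Z,7E)-7-[(2R)-4-bromo-2-hydroxy-2-[(2Z)-oct-2-en-1-yl]-5-oxocyclopent-3-en-1-ylidene]hept-5-enoate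
Conditions: HF·pyridine, THF, 0 °C
Reagents that add atoms: none
Why: Fluoride-assisted cleavage of the tertiary trimethylsilyl ether under mildly acidic conditions that should leave the dienone, the vinyl bromide, the ester and the three alkenes untouched.

**Compound list**
1 | (2Z)-oct-2-en-1-ol | CCCCC/C=C\CO | starting material
2 | (2Z)-1-bromooct-2-ene | CCCCC/C=C\CBr | intermediate
3 | 3-bromofuran | Brc1ccoc1 | starting material
4 | (3-bromofuran-2-yl)lithium | [Li]c1occc1Br | intermediate (not isolated)
5 | 3-bromo-2-(methoxymethyl)furan | COCc1occc1Br | intermediate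
6 | [4-bromo-5-(methoxymethyl)furan-2-yl]lithium | [Li]c1cc(Br)c(COC)o1 | intermediate (not isolated)
7 | 3-bromo-2-(methoxymethyl)-5-[(2Z)-oct-2-en-1-yl]furan | COCc1oc(C/C=C\CCCCC)cc1Br | intermediate
8 | (3E,7Z)-3-bromo-2-hydroxytrideca-1,3,7-trien-5-one (ring-opened dienol) | C=C(O)/C(Br)=C\C(=O)C/C=C\CCCCC | intermediate (not isolated)
9 | (4S)-2-bromo-4-hydroxy-4-[(2Z)-oct-2-en-1-yl]cyclopent-2-en-1-one | CCCCC/C=C\C[C@@]1(O)C=C(Br)C(=O)C1 | intermediate
10 | (4S)-2-bromo-4-[(2Z)-oct-2-en-1-yl]-4-[(trimethylsilyl)oxy]cyclopent-2-en-1-one | CCCCC/C=C\C[C@@]1(O[Si](C)(C)C)C=C(Br)C(=O)C1 | intermediate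
11 | methyl hex-5-enoate | C=CCCCC(=O)OC | starting material
12 | (2Z)-but-2-ene-1,4-diol | OC/C=C\CO | starting material
13 | methyl (5Z)-7-hydroxyhept-5-enoate | OC/C=C\CCCC(=O)OC | intermediate
14 | methyl (5Z)-7-oxohept-5-enoate | O=C/C=C\CCCC(=O)OC | intermediate
15 | lithium (3S)-5-bromo-3-[(2Z)-oct-2-en-1-yl]-3-[(trimethylsilyl)oxy]cyclopenta-1,4-dien-1-olate | CCCCC/C=C\C[C@@]1(O[Si](C)(C)C)C=C(Br)C(O[Li])=C1 | intermediate (not isolated)
16 | methyl (5Z)-7-[(2S)-4-bromo-5-oxo-2-[(2Z)-oct-2-en-1-yl]-2-[(trimethylsilyl)oxy]cyclopent-3-en-1-yl]-7-hydroxyhept-5-enoate (diastereomer mixture) | CCCCC/C=C\C[C@@]1(O[Si](C)(C)C)C=C(Br)C(=O)C1C(O)/C=C\CCCC(=O)OC | intermediate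
17 | methyl (5Z)-7-[(2S)-4-bromo-5-oxo-2-[(2Z)-oct-2-en-1-yl]-2-[(trimethylsilyl)oxy]cyclopent-3-en-1-yl]-7-[(methanesulfonyl)oxy]hept-5-enoate | CCCCC/C=C\C[C@@]1(O[Si](C)(C)C)C=C(Br)C(=O)C1C(OS(C)(=O)=O)/C=C\CCCC(=O)OC | intermediate (not isolated)
18 | methyl (5Z,7E)-7-[(2R)-4-bromo-5-oxo-2-[(2Z)-oct-2-en-1-yl]-2-[(trimethylsilyl)oxy]cyclopent-3-en-1-ylidene]hept-5-enoate | CCCCC/C=C\C[C@@]1(O[Si](C)(C)C)C=C(Br)C(=O)/C1=C/C=C\CCCC(=O)OC | intermediate
19 | bromovulone I, methyl (5Z,7E)-7-[(2R)-4-bromo-2-hydroxy-2-[(2Z)-oct-2-en-1-yl]-5-oxocyclopent-3-en-1-ylidene]hept-5-enoate | CCCCC/C=C\C[C@@]1(O)C=C(Br)C(=O)/C1=C/C=C\CCCC(=O)OC | target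

**Count**
Total steps: 10. Longest linear sequence: 7 (steps 2, 3, 4, 5, 8, 9, 10).

**Steps most likely to fail**

Step 4 (proposed new method). What may go wrong:
- ionisation of the primary furfuryl ether may be too slow at a temperature at which the chiral ion pair still discriminates, so the conrotation may proceed with poor enantiofacial selectivity;
- the dienol may tautomerise to the open enedione and close through the wrong enol;
- the cation may oligomerise or capture the liberated methanol.

Fallback with known chemistry, setting out from 7: the racemic Lewis-acid oxa-Piancatelli rearrangement (Dy(OTf)3, 10 mol %, t-BuOH/H2O, 80 °C) should give racemic 2-bromo-4-hydroxy-4-[(2Z)-oct-2-en-1-yl]cyclopent-2-en-1-one F1. Preparative chromatography on a chiral stationary phase (amylose tris(3,5-dimethylphenylcarbamate), supercritical CO2/i-PrOH) then separates the (4S)-enantiomer from (4R)-2-bromo-4-hydroxy-4-[(2Z)-oct-2-en-1-yl]cyclopent-2-en-1-one F2. The route is rejoined at 9.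

Step 9. What may go wrong: the E1cB elimination may show poor E/Z selectivity at the new exocyclic double bond, and the dienolate or the base may isomerise the adjacent Z alkene (the Z-enal 14 may also isomerise before it reacts in step 8).

Fallback, setting out from 10, which builds the E-alkylidene first and the Z alkene last:
- Enolate 15 is added to 2,2-dimethoxyacetaldehyde to give (4S)-2-bromo-5-(1-hydroxy-2,2-dimethoxyethyl)-4-[(2Z)-oct-2-en-1-yl]-4-[(trimethylsilyl)oxy]cyclopent-2-en-1-one F3.
- MsCl/Et3N then DBU converts it, through (4S)-2-bromo-5-[1-(methanesulfonyloxy)-2,2-dimethoxyethyl]-4-[(2Z)-oct-2-en-1-yl]-4-[(trimethylsilyl)oxy]cyclopent-2-en-1-one F4, into (4R,5E)-2-bromo-5-(2,2-dimethoxyethylidene)-4-[(2Z)-oct-2-en-1-yl]-4-[(trimethylsilyl)oxy]cyclopent-2-en-1-one F5. At this stage the geometric isomers can be separated with no other conjugated labile alkene present.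
- Aqueous CF3CO2H removes acetal and silyl ether to give (2E)-2-[(2R)-4-bromo-2-hydroxy-2-[(2Z)-oct-2-en-1-yl]-5-oxocyclopent-3-en-1-ylidene]acetaldehyde F6.
- A salt-free Z-selective Wittig reaction with methyl 5-(triphenyl-λ5-phosphanylidene)pentanoate F7 (from [4-(methoxycarbonyl)butyl]triphenylphosphonium bromide and NaN(SiMe3)2, 2.2 equiv, THF, −78 °C) forms the last Z alkene.

The route is rejoined directly at 19.

Step 3. What may go wrong: deprotonation may be incomplete or misdirected (competition from the β-position next to bromine, bromine migration on the lithiated furan), giving regioisomeric or mixed alkylation products.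

Fallback, setting out from 5: electrophilic iodination at the only free α-position (N-iodosuccinimide, DMF, 0 °C) should give 3-bromo-5-iodo-2-(methoxymethyl)furan F8. Iodine–lithium exchange (n-BuLi, THF, −78 °C), which is faster than bromine exchange, generates organolithium 6 regiospecifically. Alkylation with 2 as in step 3 rejoins the route at 7.

Further compounds
F1 | step 4 | racemic 2-bromo-4-hydroxy-4-[(2Z)-oct-2-en-1-yl]cyclopent-2-en-1-one | CCCCC/C=C\CC1(O)C=C(Br)C(=O)C1
F2 | step 4 | (4R)-2-bromo-4-hydroxy-4-[(2Z)-oct-2-en-1-yl]cyclopent-2-en-1-one | CCCCC/C=C\C[C@]1(O)C=C(Br)C(=O)C1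
F3 | step 9 | (4S)-2-bromo-5-(1-hydroxy-2,2-dimethoxyethyl)-4-[(2Z)-oct-2-en-1-yl]-4-[(trimethylsilyl)oxy]cyclopent-2-en-1-one | CCCCC/C=C\C[C@@]1(O[Si](C)(C)C)C=C(Br)C(=O)C1C(O)C(OC)OC
F4 | step 9 | (4S)-2-bromo-5-[1-(methanesulfonyloxy)-2,2-dimethoxyethyl]-4-[(2Z)-oct-2-en-1-yl]-4-[(trimethylsilyl)oxy]cyclopent-2-en-1-one | CCCCC/C=C\C[C@@]1(O[Si](C)(C)C)C=C(Br)C(=O)C1C(OS(C)(=O)=O)C(OC)OC
F5 | step 9 | (4R,5E)-2-bromo-5-(2,2-dimethoxyethylidene)-4-[(2Z)-oct-2-en-1-yl]-4-[(trimethylsilyl)oxy]cyclopent-2-en-1-one | CCCCC/C=C\C[C@@]1(O[Si](C)(C)C)C=C(Br)C(=O)/C1=C/C(OC)OC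
F6 | step 9 | (2E)-2-[(2R)-4-bromo-2-hydroxy-2-[(2Z)-oct-2-en-1-yl]-5-oxocyclopent-3-en-1-ylidene]acetaldehyde | CCCCC/C=C\C[C@@]1(O)C=C(Br)C(=O)/C1=C/C=O
F7 | step 9 | methyl 5-(triphenyl-λ5-phosphanylidene)pentanoate | COC(=O)CCCC=P(c1ccccc1)(c1ccccc1)c1ccccc1
F8 | step 3 | 3-bromo-5-iodo-2-(methoxymethyl)furan | COCc1oc(I)cc1Br
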